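**Retrosynthetic overview**

1. Feature: ring C is a 1,2,3-trisubstituted benzene (C1 carries the bridge CH2 to ring B, C2 the ether oxygen to ring D flanked on both sides, C3 the free OH). It is handled as a 2-aryloxycyclohex-2-en-1-one whose C=O carbon is C3, whose oxygen-bearing alkene carbon is C2 and whose free β-CH is C1.
2. Marchantin C ⇐ ring-A O-demethylation ⇐ aromatisation of a macrocyclic 2-aryloxy-3-alkylcyclohexanone (ring C becomes aromatic last).
3. 18-Membered macrocycle ⇐ radical conjugate addition of the ring-B CH2CH2 radical to the enone β-carbon of a seco iodide (forms the bond bridge-CH2 to C1 of ring C).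
4. Seco iodide ⇐ ring-D phenol + 2,3-epoxycyclohexanone (O–C2 bond); A–D bibenzyl ⇐ Wittig/hydrogenation; A–O–B ether ⇐ Ullmann coupling of isovanillin with silyl-protected 2-(4-bromophenyl)ethanol.
5. Ring order: arenes A, B and D are bought; the cyclohexenone (future ring C) is attached to ring D, the macrocycle is closed, then ring C is aromatised.

Key step: step 10

Remark: marchantin C has no stereocentre and is achiral, so no step has to control configuration. Compounds 11, 12, 16 and 17 are racemic (16 and 17 also diastereomer mixtures) and all their sp3 centres are erased by step 11.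

**Route**

Step 1
Reactants: 1 2-(4-bromophenyl)ethanol
Product: 2 [2-(4-bromophenyl)ethoxy](tert-butyl)dimethylsilane
Conditions: TBSCl, imidazole, DMF, 0 °C → rt
Reagents that add atoms: tert-butyldimethylsilyl chloride, CC(C)(C)[Si](C)(C)Cl
Why: Standard silylation of a primary alcohol, so that in step 2 only the phenol oxygen can couple with the aryl bromide.

Step 2
Reactants: 2 [2-(4-bromophenyl)ethoxy](tert-butyl)dimethylsilane; 3 isovanillin
Product: 4 3-{4-[2-(tert-butyldimethylsilyloxy)ethyl]phenoxy}-4-methoxybenzaldehyde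
Conditions: CuI (10 mol%), N,N-dimethylglycine·HCl (30 mol%), Cs2CO3, 1,4-dioxane, 100 °C, Ar
Reagents that add atoms: none
Why: Ligand-accelerated Ullmann diaryl ether synthesis, which should couple an electron-neutral aryl bromide with the ortho-methoxy phenoxide while the non-enolisable aldehyde and the silyl ether survive carbonate base.

Step 3
Reactants: 5 3-(benzyloxy)benzyl alcohol
Product: 6 [3-(benzyloxy)benzyl]triphenylphosphonium bromide
Conditions: Ph3P·HBr, MeCN, reflux
Reagents that add atoms: triphenylphosphine hydrobromide, Br.c1ccc(cc1)P(c1ccccc1)c1ccccc1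
Why: The benzylic alcohol is converted via the benzylic bromide into the phosphonium salt in one operation, under conditions too mild to cleave the aryl benzyl ether.

Step 4
Reactants: 6 [3-(benzyloxy)benzyl]triphenylphosphonium bromide; 4 3-{4-[2-(tert-butyldimethylsilyloxy)ethyl]phenoxy}-4-methoxybenzaldehyde
Product: 8 1-(3-benzyloxyphenyl)-2-(3-{4-[2-(tert-butyldimethylsilyloxy)ethyl]phenoxy}-4-methoxyphenyl)ethene (E/Z mixture), via phosphonium ylide 7 (not isolated)
Conditions: KOt-Bu, THF, 0 °C; then 4, 0 °C → rt
Reagents that add atoms: none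
Why: Wittig olefination with a semi-stabilised benzylic ylide, whose E/Z mixture is of no consequence because the alkene is hydrogenated in step 5.

Step 5
Reactants: 8 1-(3-benzyloxyphenyl)-2-(3-{4-[2-(tert-butyldimethylsilyloxy)ethyl]phenoxy}-4-methoxyphenyl)ethene
Product: 9 3-[2-(3-{4-[2-(tert-butyldimethylsilyloxy)ethyl]phenoxy}-4-methoxyphenyl)ethyl]phenol
Conditions: H2 (1 atm), 10% Pd/C, EtOAc, rt
Reagents that add atoms: none
Why: Catalytic hydrogenation should saturate the stilbene and hydrogenolyse the O-benzyl group in the same operation, while the diaryl ether and the silyl ether are inert in EtOAc.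

Step 6
Reactants: 10 cyclohex-2-en-1-one
Product: 11 2,3-epoxycyclohexanone (7-oxabicyclo[4.1.0]heptan-2-one, racemic)
Conditions: 30% aq. H2O2, NaOH (cat.), MeOH, 0–10 °C
Reagents that add atoms: hydrogen peroxide, OO
Why: Weitz–Scheffer nucleophilic epoxidation of the enone; the cis ring fusion is enforced by the ring, and the racemic centres are destroyed in step 7.

Step 7
Reactants: 9 3-[2-(3-{4-[2-(tert-butyldimethylsilyloxy)ethyl]phenoxy}-4-methoxyphenyl)ethyl]phenol; 11 2,3-epoxycyclohexanone
Product: 13 2-{3-[2-(3-{4-[2-(tert-butyldimethylsilyloxy)ethyl]phenoxy}-4-methoxyphenyl)ethyl]phenoxy}cyclohex-2-en-1-one, via trans-hydroxy ketone 12 (not isolated)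
Conditions: KH (0.2 equiv), DMPU, THF, reflux; 11 (1.5 equiv)
Reagents that add atoms: none
Why: Phenoxide opening of the α,β-epoxy ketone at the α-carbon (anti SN2, giving trans 12) followed by E1cB loss of water gives the 2-aryloxyenone; the hydroxide released regenerates phenoxide, so the base is catalytic, and both transient stereocentres vanish.

Step 8
Reactants: 13 2-{3-[2-(3-{4-[2-(tert-butyldimethylsilyloxy)ethyl]phenoxy}-4-methoxyphenyl)ethyl]phenoxy}cyclohex-2-en-1-one
Product: 14 2-{3-[2-(3-{4-(2-hydroxyethyl)phenoxy}-4-methoxyphenyl)ethyl]phenoxy}cyclohex-2-en-1-one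
Conditions: TBAF, AcOH, THF, 0 °C → rt
Reagents that add atoms: none
Why: Fluoride desilylation of the primary silyl ether, buffered with acetic acid so that no alkoxide or fluoride base acts on the enone.

Step 9
Reactants: 14 2-{3-[2-(3-{4-(2-hydroxyethyl)phenoxy}-4-methoxyphenyl)ethyl]phenoxy}cyclohex-2-en-1-one
Product: 15 2-{3-[2-(3-{4-(2-iodoethyl)phenoxy}-4-methoxyphenyl)ethyl]phenoxy}cyclohex-2-en-1-one (seco iodide)
Conditions: PPh3, I2, imidazole, CH2Cl2, 0 °C → rt, dark
Reagents that add atoms: iodine, II
Why: Appel-type iodination of the primary alcohol through the alkoxyphosphonium salt under near-neutral conditions that leave the enone and its aryl enol ether untouched.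

Step 10
Reactants: 15 seco iodide
Product: 16 macrocyclic 2-aryloxy-3-alkylcyclohexanone (18-membered ring; racemic cis/trans mixture)
Conditions: (Me3Si)3SiH (1.5 equiv) and AIBN (0.3 equiv) added by syringe pump over 10 h to 15 (2 mM) in degassed PhH, 80 °C
Reagents that add atoms: none
Why: The silyl radical abstracts iodine from 15, the nucleophilic primary 2-arylethyl radical adds to the β-carbon of the 2-aryloxyenone, and the resulting α-keto-α-aryloxy radical takes hydrogen from the silane and carries the chain. The closest known reaction type is the Giese addition run as a radical macrocyclisation of an ω-iodoalkyl enone. The 18-membered ring closes in the 18-endo-trig mode, both alkene carbons ending up inside the ring. Two sp3 centres (C2 and C3 of the cyclohexanone) form without control, which is acceptable because both become sp2 in step 11. The step needs β-regioselectivity, secured by polarity matching at the only electron-poor alkene and by the β-carbon being an open CH. It also needs ring closure ahead of direct reduction and oligomerisation, secured by high dilution, slow addition of a slow hydrogen donor and a tether in which the crowded ring is not yet a flat arene.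

Step 11
Reactants: 16 macrocyclic 2-aryloxy-3-alkylcyclohexanone
Product: 18 marchantin C ring-A methyl ether (ring C now a 2-aryloxy-3-alkylphenol), via macrocyclic cyclohexenone 17 (not isolated)
Conditions: Pd(TFA)2 (5 mol%), 2-(dimethylamino)pyridine (10 mol%), TsOH (20 mol%), O2 (1 atm), DMSO, 80 °C
Reagents that add atoms: none
Why: Pd(II)-catalysed aerobic dehydrogenation, in which two rounds of Pd-enolate formation and β-hydride elimination followed by tautomerisation should turn the cyclohexanone into the phenol, placing the OH at the former carbonyl carbon and erasing both sp3 centres.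

Step 12
Reactants: 18 marchantin C ring-A methyl ether
Product: 19 marchantin C
Conditions: BBr3, CH2Cl2, −78 → 0 °C; then H2O
Reagents that add atoms: none
Why: Lewis-acid cleavage of the aryl methyl ether by BBr3, which does not cleave diaryl ethers.

**Compound list**

1 | 2-(4-bromophenyl)ethanol | OCCc1ccc(Br)cc1 | starting material
2 | [2-(4-bromophenyl)ethoxy](tert-butyl)dimethylsilane | CC(C)(C)[Si](C)(C)OCCc1ccc(Br)cc1 | intermediate
3 | isovanillin (3-hydroxy-4-methoxybenzaldehyde) | COc1ccc(C=O)cc1O | starting material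
4 | 3-{4-[2-(tert-butyldimethylsilyloxy)ethyl]phenoxy}-4-methoxybenzaldehyde | COc1ccc(C=O)cc1Oc1ccc(CCO[Si](C)(C)C(C)(C)C)cc1 | intermediate
5 | 3-(benzyloxy)benzyl alcohol | OCc1cccc(OCc2ccccc2)c1 | starting material
6 | [3-(benzyloxy)benzyl]triphenylphosphonium bromide | [Br-].c1ccc(COc2cccc(C[P+](c3ccccc3)(c3ccccc3)c3ccccc3)c2)cc1 | intermediate
7 | [3-(benzyloxy)benzylidene]triphenylphosphorane (ylide, not isolated) | c1ccc(COc2cccc(C=P(c3ccccc3)(c3ccccc3)c3ccccc3)c2)cc1 | intermediate
8 | 1-(3-benzyloxyphenyl)-2-(3-{4-[2-(tert-butyldimethylsilyloxy)ethyl]phenoxy}-4-methoxyphenyl)ethene, E/Z mixture | COc1ccc(C=Cc2cccc(OCc3ccccc3)c2)cc1Oc1ccc(CCO[Si](C)(C)C(C)(C)C)cc1 | intermediate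
9 | 3-[2-(3-{4-[2-(tert-butyldimethylsilyloxy)ethyl]phenoxy}-4-methoxyphenyl)ethyl]phenol | COc1ccc(CCc2cccc(O)c2)cc1Oc1ccc(CCO[Si](C)(C)C(C)(C)C)cc1 | intermediate
10 | cyclohex-2-en-1-one | O=C1CCCC=C1 | starting material
11 | 2,3-epoxycyclohexanone, cis-fused, racemic (one enantiomer drawn) | O=C1CCC[C@H]2O[C@H]21 | intermediate
12 | trans-2-aryloxy-3-hydroxycyclohexanone from 9 and 11, racemic (one enantiomer drawn; not isolated) | COc1ccc(CCc2cccc(O[C@@H]3C(=O)CCC[C@H]3O)c2)cc1Oc1ccc(CCO[Si](C)(C)C(C)(C)C)cc1 | intermediate
13 | 2-{3-[2-(3-{4-[2-(tert-butyldimethylsilyloxy)ethyl]phenoxy}-4-methoxyphenyl)ethyl]phenoxy}cyclohex-2-en-1-one | COc1ccc(CCc2cccc(OC3=CCCCC3=O)c2)cc1Oc1ccc(CCO[Si](C)(C)C(C)(C)C)cc1 | intermediate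
14 | 2-{3-[2-(3-{4-(2-hydroxyethyl)phenoxy}-4-methoxyphenyl)ethyl]phenoxy}cyclohex-2-en-1-one | COc1ccc(CCc2cccc(OC3=CCCCC3=O)c2)cc1Oc1ccc(CCO)cc1 | intermediate
15 | 2-{3-[2-(3-{4-(2-iodoethyl)phenoxy}-4-methoxyphenyl)ethyl]phenoxy}cyclohex-2-en-1-one (seco iodide) | COc1ccc(CCc2cccc(OC3=CCCCC3=O)c2)cc1Oc1ccc(CCI)cc1 | intermediate
16 | macrocyclic 2-aryloxy-3-alkylcyclohexanone, racemic cis/trans mixture (drawn without configuration) | COc1ccc2cc1Oc1ccc(cc1)CCC1CCCC(=O)C1Oc1cccc(c1)CC2 | intermediate
17 | macrocyclic 6-aryloxy-5-alkylcyclohex-2-enone, diastereomer mixture (drawn without configuration; not isolated) | COc1ccc2cc1Oc1ccc(cc1)CCC1CC=CC(=O)C1Oc1cccc(c1)CC2 | intermediate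
18 | marchantin C ring-A methyl ether | COc1ccc2cc1Oc1ccc(cc1)CCc1cccc(O)c1Oc1cccc(c1)CC2 | intermediate
19 | marchantin C | Oc1ccc2cc1Oc1ccc(cc1)CCc1cccc(O)c1Oc1cccc(c1)CC2 | target

**Step count**

Total: 12 steps. Longest linear sequence: 10 steps (1, 2, 4, 5, 7, 8, 9, 10, 11, 12).

**Steps most likely to fail**

Step 10 (radical macrocyclisation). The primary radical may be reduced by the silane before the 18-membered ring closes. The chain may also die at the stabilised adduct radical, or the radical may add intermolecularly and give oligomers. The fallback closes the same bond by an ionic, reversible ring closure. Setting out from iodide 15, silver nitrite in Et2O (Victor Meyer reaction) should give the primary nitroalkane F1. DBU in MeCN at 2 mM should then close the ring by intramolecular Michael addition of the nitronate to the same enone β-carbon, giving the macrocyclic γ-nitro ketone F2 under thermodynamic control. Radical denitration of the secondary nitro group with Bu3SnH/AIBN in toluene at 110 °C comes back to the route at ketone 16.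

Step 11 (aerobic dehydrogenation). The catalytic cycle may stall after the first dehydrogenation, or the catalyst may deposit as palladium black. The hot acidic, oxidising medium may also degrade the α-aryloxy ketone. The fallback aromatises stepwise and stoichiometrically through regiodefined silyl enol ethers at room temperature. From 16, LDA/TMSCl at −78 °C should give the kinetic silyl enol ether F3 on the CH2 side, and Saegusa–Ito oxidation (Pd(OAc)2, MeCN) should give enone 17, now isolated. A second LDA/TMSCl treatment should give the cross-conjugated 2-silyloxydiene F4, and a second Saegusa–Ito oxidation a cyclohexa-2,5-dienone that tautomerises to phenol 18, where the route resumes.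

Step 7 (aryloxyenone formation). The base may consume the epoxy ketone by self-condensation or isomerisation before the phenoxide opens it. Opening at the β-carbon would give an adduct that cannot dehydrate to the enone. The fallback forms the O–C2 bond by carbenoid O–H insertion and sets the enone by carbonyl transposition. Diazo transfer (p-acetamidobenzenesulfonyl azide, Et3N, MeCN) to commercial cyclohexane-1,3-dione should give 2-diazocyclohexane-1,3-dione F5. Setting out from phenol 9, Rh2(OAc)4-catalysed O–H insertion of F5 should give the 2-aryloxy-1,3-dione F6 (enol form), and TMSCHN2/MeOH the methyl vinylogous ester F7. DIBAL-H 1,2-reduction to the allylic alcohol F8 and hydrolysis with dilute aqueous oxalic acid (Stork–Danheiser transposition) come back to the route at aryloxyenone 13.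

**Further compounds**

F1 | step 10 | 2-{3-[2-(3-{4-(2-nitroethyl)phenoxy}-4-methoxyphenyl)ethyl]phenoxy}cyclohex-2-en-1-one | COc1ccc(CCc2cccc(OC3=CCCCC3=O)c2)cc1Oc1ccc(CC[N+](=O)[O-])cc1
F2 | step 10 | macrocyclic 2-aryloxy-3-(1-nitroalkyl)cyclohexanone, diastereomer mixture | COc1ccc2cc1Oc1ccc(cc1)CC([N+](=O)[O-])C1CCCC(=O)C1Oc1cccc(c1)CC2
F3 | step 11 | kinetic trimethylsilyl enol ether of 16 | COc1ccc2cc1Oc1ccc(cc1)CCC1CCC=C(O[Si](C)(C)C)C1Oc1cccc(c1)CC2
F4 | step 11 | 2-trimethylsilyloxy-1,3-diene from 17 | COc1ccc2cc1Oc1ccc(cc1)CCC1CC=CC(O[Si](C)(C)C)=C1Oc1cccc(c1)CC2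
F5 | step 7 | 2-diazocyclohexane-1,3-dione | [N-]=[N+]=C1C(=O)CCCC1=O
F6 | step 7 | 2-aryloxy-3-hydroxycyclohex-2-en-1-one (enol of the 2-aryloxy-1,3-dione) from 9 | COc1ccc(CCc2cccc(OC3=C(O)CCCC3=O)c2)cc1Oc1ccc(CCO[Si](C)(C)C(C)(C)C)cc1
F7 | step 7 | 2-aryloxy-3-methoxycyclohex-2-en-1-one | COc1ccc(CCc2cccc(OC3=C(OC)CCCC3=O)c2)cc1Oc1ccc(CCO[Si](C)(C)C(C)(C)C)cc1
F8 | step 7 | 2-aryloxy-3-methoxycyclohex-2-en-1-ol, racemic | COc1ccc(CCc2cccc(OC3=C(OC)CCCC3O)c2)cc1Oc1ccc(CCO[Si](C)(C)C(C)(C)C)cc1
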